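Assumption: the target is drawn as the free bis(hydrogen sulfate); aryl hydrogen sulfates are strong acids that hydrolyse themselves, so 16 and 17 are made and handled as disodium salts and are listed in the neutral acid form, which a cold H+-form cation-exchange resin releases from the salt.

## Structural features

The target is a diaryl ether of two phloroglucinol-type benzene rings and has no stereocentre, so no stereocentres stand next to each other and the problem is one of connectivity and of telling five phenolic oxygens apart. Ring A (C1–C6) carries the ether oxygen at C1, a free hydroxyl at C3 and a sulfate monoester at C5. Ring B (C1'–C6') is bonded to the same oxygen through C1', with free hydroxyls at C2' and C6' and the second sulfate at C4'. Ring B is locally symmetric about the C1'–C4' axis, whereas the two remaining oxygens of ring A differ, so ring A must be desymmetrised at some stage. The fragile parts are the two aryl sulfate monoesters (ionic, cleaved by aqueous acid, awkward to purify) and the electron-rich polyphenol rings, which oxidise readily as phenoxides and are open to attack by carbon electrophiles. The real difficulties are the C1'–O bond, which lies between two ortho oxygen substituents on an electron-rich ring and is a poor candidate for aryl–oxygen coupling, and the delivery of exactly the C5 and C4' oxygens to sulfation. The key step uses the fact that ring B is the aromatic tautomer of a cyclohexane-1,3,5-trione bearing the aryloxy group on C1', that is, a 2-aryloxy-3,5-dioxohexanoate folded so that C1' meets C2'; keeping the C4' oxygen as a benzyl enol ether in that chain distinguishes it from the C2' and C6' oxygens from the moment ring B forms.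

## Logic of the disconnections

17 to 16: the three O–Si bonds at C3–O, C2'–O and C6'–O are the last to be cleaved. Sulfate monoesters tolerate fluoride and mild base but not acid, so a fluoride step is the safest final unmasking. The precursor 16 is lipophilic enough to be purified as a salt. The forward step must avoid acid and finish by ion exchange.

16 to 15: the two O–S bonds at C5–O and C4'–O are cut. Charged groups go in as late as possible, which leaves a neutral diol that can be chromatographed. The forward step needs exactly two free, unhindered phenols and silyl ethers that survive the SO3 complex.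

15 to 14: the two O–benzyl bonds are cut. Benzyl marks the two sulfate positions and is removed by hydrogenolysis, which silyl ethers do not feel. The forward step must run in a neutral, aprotic medium.

14 to 13: the two O–Si bonds at C2' and C6' are cut. These hydroxyls appear free in the ring-forming step and are capped with the same silyl group as ring A carries, so one fluoride step later removes all three. Both phenols lie ortho to the aryloxy group, so a silyl triflate is needed.

13 to 11: the C1'–C2' bond is cut and ring B opens to the acyclic keto enol-ether ester. The C1'–O bond then never has to be made on an arene, one ring and one C–C bond disappear, and the C4' oxygen is already differentiated. In 11 the most acidic site is the C5' methylene and not C1', so the forward step must run under equilibrating conditions in which acylation through carbon is the only irreversible outcome.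

11 to 5 and 8: the C5'–C6' bond is cut between the γ-carbon of 8 and the acyl carbon of 5. This gives a two-carbon acyl donor carrying ring A and a four-carbon vinylogous ester of similar size. The forward step must be γ-selective and stop after one addition, which is why 5 is an N-methoxy-N-methylamide.

8 to 6 and 7: the vinyl C–O bond at the future C4' is cut. Ester and enol ether carry the same benzyl group, so later alkoxide exchange changes nothing. The forward step must give the (E) isomer, which is the thermodynamic one.

5 to 4, then to 2 and 3: first the ring A O–Si bond, then the O–CH2 bond between the ring A oxygen and the future C1' are cut. The ether oxygen is joined to C1' by substitution at an sp3 carbon, and using 3 puts the amide in place without a separate step. The price is mono-alkylation of a symmetric diol, which is statistical and calls for an excess of 2.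

2 to 1: one O–benzyl bond is cut, leading to the cheapest possible arene. The forward step is a statistical mono-benzylation in which oxygen must be favoured over ring carbon.

## Other disconnections considered

Alternative 1: The cut goes through the two C–O bonds that end up carrying the sulfates, C5–O and C4'–O. It leads back to tert-butyl{3-[2,6-bis(tert-butyldimethylsilyloxy)phenoxy]phenoxy}dimethylsilane A2, a diaryl ether with only three ring oxygens. Forward, [Ir(OMe)(cod)]2 with 4,4'-di-tert-butyl-2,2'-bipyridine and bis(pinacolato)diboron would borylate A2 at the only two C–H bonds without an ortho substituent, C5 and C4'. KHSO5 added to the same pot would then convert both C–B bonds into phenols, giving 3-[2,6-bis(tert-butyldimethylsilyloxy)-4-hydroxyphenoxy]-5-(tert-butyldimethylsilyloxy)phenol A1. In its favour, steric control of iridium borylation is a dependable regiochemical rule, the five oxygens are differentiated by the catalyst with no statistical step, and A1 is the tert-butyldimethylsilyl counterpart of 15, so only sulfation and desilylation remain. Against it, A2 requires the C1'–O bond to be made by copper-mediated coupling of a 2,6-dioxygenated phenol, the kind of hindered coupling the chosen plan avoids, although with no para oxygen on ring B it is a milder case. Both rings must be borylated to completion, and the 4-aryloxyphenol formed on ring B is exposed to over-oxidation by the peroxymonosulfate. On step economy the alternative is clearly the better plan (about six steps against ten, none statistical). On protecting-group logic it is the equal of the chosen plan, since both end at a tris-silyl diol. Mechanistically its selectivity rests on established catalyst control, whereas the chosen key step rests on an equilibrium between enolates. The chosen plan keeps the advantages that no aryl–oxygen coupling and no precious-metal catalyst are needed and that every ring oxygen comes from a cheap oxygenated building block.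

Alternative 2: Ring A is cut at C3–C4 and C5–C6 and grown on the ether oxygen from 3-[2,6-bis(benzyloxy)-4-(triisopropylsilyloxy)phenoxy]cyclobut-2-en-1-one A4 and ethynyloxy(triisopropyl)silane A5. On heating, A4 would open to a vinylketene, add A5, reopen and electrocyclise. Ring A would then appear as 3-[2,6-bis(benzyloxy)-4-(triisopropylsilyloxy)phenoxy]-5-(triisopropylsilyloxy)phenol A3, with the C3 hydroxyl free (from the ketene carbonyl) and the C5 oxygen silylated (from the ynol ether). In its favour, ring A is formed already desymmetrised, which is better than the two statistical etherifications of the chosen plan. The regiochemistry is fixed by the polarisation of the ynol ether, and the ether oxygen is attached to C1 by addition–elimination on a vinylogous ester, not by aryl coupling. After benzylation of the C3 hydroxyl, the end game (desilylation, sulfation, hydrogenolysis) finishes with a step whose only by-product is toluene, arguably cleaner than a fluoride step on a bis-sulfate. Against it, the phenol needed for A4 is a fully differentiated tetra-oxygenated ring B that must be made and protected first, so the difficulty is moved and not removed. A4 and A5 are sensitive reagents that each take several steps, and a four-stage pericyclic cascade must be run hot on a substrate with silyl ethers and a strained enol ether. Both plans need four steps after the key step and are equal there; before it the alternative is expected to be longer. The benzannulation is the better controlled key step as regards regiochemistry, while the chosen Claisen closure is simpler in reagents and scale.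

Alternative 3: Ring B is cut at C2'–C3' and C6'–C5'. One fragment is dibenzyl 2-[3-(benzyloxy)-5-(triisopropylsilyloxy)phenoxy]propanedioate A7, which supplies C1' with its two carbonyl carbons. The other is dibenzyl (E)-3-(benzyloxy)pent-2-enedioate A8, which supplies C3', C4' and C5'. With NaOCH2Ph in hot toluene the two would condense twice (an intermolecular Claisen acylation, then a Dieckmann-type closure) to dibenzyl 2-(benzyloxy)-5-[3-(benzyloxy)-5-(triisopropylsilyloxy)phenoxy]-4,6-dihydroxybenzene-1,3-dicarboxylate A6. In its favour, the plan is convergent, masks the C4' oxygen in the same way as the chosen plan, and attaches the ether oxygen at an sp3 carbon just as the chosen plan does (equal). The most acidic carbon of A8 is also the one that must act as nucleophile, which is better than in 11, where the most acidic site is not the reacting one. Against it, the central C–H of A7 is itself acidic, and once it is deprotonated both ester carbonyls of A7 are deactivated as acyl donors, so the first condensation would have to be forced thermally. A6 also carries two ester groups that the target lacks. Their removal by hydrogenolysis and decarboxylation cannot be separated from cleavage of the benzyl ethers, so the C2' and C6' hydroxyls, hydrogen-bonded to ortho esters and flanked on both sides, would have to be silylated first. Ring A still has to be desymmetrised statistically (equal). In step economy the alternative matches the chosen plan up to the key step and is about one operation longer after it. It forms two ring bonds in one step against one, at the price of a fully substituted, more crowded ring B.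

Key step: step 6

## Steps

Step 1
Reactants: 1 benzene-1,3,5-triol (phloroglucinol)
Product: 2 5-(benzyloxy)benzene-1,3-diol
Conditions: 1 (3 equiv), BnBr (1 equiv), K2CO3 (1 equiv), DMF, 0 °C to rt; excess 1 removed by aqueous wash
Reagents that add atoms: benzyl bromide, BrCc1ccccc1
Why: Williamson O-benzylation of a phenoxide; in DMF with carbonate the oxygen of the mono-anion is alkylated in preference to ring carbon, and the threefold excess of the cheap, water-soluble triol biases the statistical mixture toward the mono-ether.

Step 2
Reactants: 2 5-(benzyloxy)benzene-1,3-diol; 3 2-chloro-N-methoxy-N-methylacetamide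
Product: 4 2-[3-(benzyloxy)-5-hydroxyphenoxy]-N-methoxy-N-methylacetamide
Conditions: 2 (2 equiv), 3 (1 equiv), K2CO3 (1.1 equiv), NaI (0.1 equiv), MeCN, 60 °C; unreacted 2 recovered
Reagents that add atoms: none
Why: Williamson alkylation (SN2 with in situ Finkelstein exchange by iodide) of one phenoxide of the symmetric diol at the sp3 carbon that becomes C1', so the future C1'–O bond exists before C1' is part of an arene. The excess of 2 keeps dialkylation low.

Step 3
Reactants: 4 2-[3-(benzyloxy)-5-hydroxyphenoxy]-N-methoxy-N-methylacetamide
Product: 5 2-[3-(benzyloxy)-5-(triisopropylsilyloxy)phenoxy]-N-methoxy-N-methylacetamide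
Conditions: TIPSCl (1.2 equiv), imidazole (2.5 equiv), DMF, rt
Reagents that add atoms: chlorotri(propan-2-yl)silane (TIPSCl), CC(C)[Si](Cl)(C(C)C)C(C)C
Why: Standard silylation of a phenol with a silyl chloride and imidazole; the bulky triisopropylsilyl ether tolerates the amide base of step 5 and the hydrogenolysis of step 8.

Step 4
Reactants: 6 benzyl 3-oxobutanoate (benzyl acetoacetate); 7 benzyl alcohol
Product: 8 benzyl (E)-3-(benzyloxy)but-2-enoate
Conditions: 7 (1.5 equiv), TsOH·H2O (5 mol%), toluene, reflux, Dean–Stark trap
Reagents that add atoms: none
Why: Acid-catalysed enol etherification of a β-keto ester with azeotropic removal of water; the conjugated (E) isomer, with benzyloxy trans and methyl cis to the ester, is the thermodynamic product, and transesterification by 7 is degenerate because the ester is already benzyl.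

Step 5
Reactants: 8 benzyl (E)-3-(benzyloxy)but-2-enoate; 5 2-[3-(benzyloxy)-5-(triisopropylsilyloxy)phenoxy]-N-methoxy-N-methylacetamide
Product: 11 benzyl (E)-3-(benzyloxy)-6-[3-(benzyloxy)-5-(triisopropylsilyloxy)phenoxy]-5-oxohex-2-enoate, via lithium dienolate 9 (not isolated), via lithium hemiaminal adduct 10 (not isolated)
Conditions: 8 (2 equiv), LiN(iPr)2 (2 equiv), THF, −78 °C; then 5 (1 equiv), −78 °C; aq NH4Cl at −78 °C
Reagents that add atoms: none
Why: γ-Deprotonation of the vinylogous ester (the methyl group syn to the lithium-coordinated carbonyl) gives dienolate 9, which is acylated at its γ-carbon by the N-methoxy-N-methylamide (Weinreb ketone synthesis, a Claisen-type acylation). The chelated adduct 10 survives until the cold quench, which prevents double addition and keeps the product away from base. Reaction through the cisoid dienolate returns the C2=C3 bond in the (E) geometry, which is also the more stable one.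

Step 6
Reactants: 11 benzyl (E)-3-(benzyloxy)-6-[3-(benzyloxy)-5-(triisopropylsilyloxy)phenoxy]-5-oxohex-2-enoate
Product: 13 5-(benzyloxy)-2-[3-(benzyloxy)-5-(triisopropylsilyloxy)phenoxy]benzene-1,3-diol, via cyclohexenedione tautomer 12 (not isolated)
Conditions: NaH (3 equiv), BnOH (0.2 equiv), THF (0.02 M), 0 °C to 60 °C, argon; cold aq NH4Cl
Reagents that add atoms: none
Why: The ketone enolate at C1' adds to the benzyl ester carbonyl C2' and benzyloxide is expelled (intramolecular Claisen, Dieckmann-type, condensation); the cyclic enedione 12 enolises at once to the arene, which is held as its sodium salt. The closest known reaction type is the base-mediated Claisen cyclisation of 3,5-dioxohexanoate esters to phloroglucinols, the laboratory counterpart of polyketide folding, here with one carbonyl masked as an enol ether. The ring closes in the 6-(enolendo)-exo-trig mode, because the enolate double bond C1'=C6' lies inside the new ring and the ester C=O outside it; no stereocentre is created. The first equivalent of base removes the more acidic C5' methylene, whose enolate can reach the ester only through oxygen, and the benzyl alcohol/benzyloxide couple shuttles protons so that the less populated C1' enolate, acidified by the aryloxy group, stays available. The selectivity needed is acylation through carbon and not through the ketone enol oxygen (lactonisation); it is secured thermodynamically, since O-acylation is undone by benzyloxide while the carbocycle, once enolised to the arene and deprotonated, cannot revert. Because the enol ether is (E), the ester carbon and the ketone-bearing arm sit on the same side of the double bond, and since ester and enol ether carry the same benzyl group, transesterification and addition–elimination of benzyloxide at C4' change nothing. High dilution holds back intermolecular condensation, exclusion of air protects the electron-rich phenoxide, and any ring A silyl group lost to benzyloxide is restored in step 7.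

Step 7
Reactants: 13 5-(benzyloxy)-2-[3-(benzyloxy)-5-(triisopropylsilyloxy)phenoxy]benzene-1,3-diol
Product: 14 5-(benzyloxy)-2-[3-(benzyloxy)-5-(triisopropylsilyloxy)phenoxy]-1,3-bis(triisopropylsilyloxy)benzene
Conditions: TIPSOTf (3 equiv), 2,6-lutidine (4 equiv), CH2Cl2, 0 °C to rt
Reagents that add atoms: triisopropylsilyl trifluoromethanesulfonate (TIPSOTf), CC(C)[Si](OS(=O)(=O)C(F)(F)F)(C(C)C)C(C)C
Why: A silyl triflate with a hindered pyridine base is the standard way to silylate phenols ortho to a bulky substituent. Using the same silyl group as on ring A means one fluoride step later unmasks all three hydroxyls.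

Step 8
Reactants: 14 5-(benzyloxy)-2-[3-(benzyloxy)-5-(triisopropylsilyloxy)phenoxy]-1,3-bis(triisopropylsilyloxy)benzene
Product: 15 3-[4-hydroxy-2,6-bis(triisopropylsilyloxy)phenoxy]-5-(triisopropylsilyloxy)phenol
Conditions: H2 (1 atm), Pd/C (10% Pd on carbon), EtOAc, rt
Reagents that add atoms: none
Why: Catalytic hydrogenolysis of benzyl aryl ethers over palladium on carbon; in neutral ethyl acetate the aryl silyl ethers and the diaryl ether are inert, so exactly the C5 and C4' hydroxyls are set free.

Step 9
Reactants: 15 3-[4-hydroxy-2,6-bis(triisopropylsilyloxy)phenoxy]-5-(triisopropylsilyloxy)phenol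
Product: 16 3-[4-(sulfooxy)-2,6-bis(triisopropylsilyloxy)phenoxy]-5-(triisopropylsilyloxy)phenyl hydrogen sulfate (isolated as the disodium salt)
Conditions: SO3·pyridine (6 equiv), pyridine, 25 to 40 °C; aq NaHCO3
Reagents that add atoms: sulfur trioxide–pyridine complex, [O-]S(=O)(=O)[n+]1ccccc1
Why: O-Sulfonation of phenols with the pyridine–SO3 complex; both free hydroxyls are flanked only by ring hydrogens and are the only nucleophiles left, while the silyl ethers are stable in anhydrous pyridine.

Step 10
Reactants: 16 3-[4-(sulfooxy)-2,6-bis(triisopropylsilyloxy)phenoxy]-5-(triisopropylsilyloxy)phenyl hydrogen sulfate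
Product: 17 3-[2,6-dihydroxy-4-(sulfooxy)phenoxy]-5-hydroxyphenyl hydrogen sulfate (the target, isolated as the disodium salt)
Conditions: Bu4NF (3.5 equiv), AcOH (3.5 equiv), THF, 0 °C to rt; Na+-form cation-exchange resin; C18 reversed-phase chromatography
Reagents that add atoms: none
Why: Fluoride cleaves aryl silyl ethers by forming the strong Si–F bond, whereas aryl sulfate monoester anions do not react with fluoride. Buffering with acetic acid keeps the liberated polyphenol protonated, and so less prone to air oxidation, without reaching the acidity at which sulfates hydrolyse.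

## Compound list

1 | benzene-1,3,5-triol (phloroglucinol) | Oc1cc(O)cc(O)c1 | starting material
2 | 5-(benzyloxy)benzene-1,3-diol | Oc1cc(O)cc(OCc2ccccc2)c1 | intermediate
3 | 2-chloro-N-methoxy-N-methylacetamide | CON(C)C(=O)CCl | starting material
4 | 2-[3-(benzyloxy)-5-hydroxyphenoxy]-N-methoxy-N-methylacetamide | CON(C)C(=O)COc1cc(O)cc(OCc2ccccc2)c1 | intermediate
5 | 2-[3-(benzyloxy)-5-(triisopropylsilyloxy)phenoxy]-N-methoxy-N-methylacetamide | CON(C)C(=O)COc1cc(OCc2ccccc2)cc(O[Si](C(C)C)(C(C)C)C(C)C)c1 | intermediate
6 | benzyl 3-oxobutanoate (benzyl acetoacetate) | CC(=O)CC(=O)OCc1ccccc1 | starting material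
7 | benzyl alcohol | OCc1ccccc1 | starting material
8 | benzyl (E)-3-(benzyloxy)but-2-enoate | O=C(OCc1ccccc1)/C=C(C)/OCc1ccccc1 | intermediate
9 | lithium 1,3-bis(benzyloxy)buta-1,3-dien-1-olate (ketene acetal geometry not defined; not isolated) | [Li]OC(OCc1ccccc1)=CC(=C)OCc1ccccc1 | intermediate
10 | benzyl (E)-3-(benzyloxy)-6-[3-(benzyloxy)-5-(triisopropylsilyloxy)phenoxy]-5-(lithiooxy)-5-[methoxy(methyl)amino]hex-2-enoate (racemic; not isolated) | O=C(OCc1ccccc1)/C=C(/OCc1ccccc1)CC(O[Li])(N(C)OC)COc1cc(OCc2ccccc2)cc(O[Si](C(C)C)(C(C)C)C(C)C)c1 | intermediate
11 | benzyl (E)-3-(benzyloxy)-6-[3-(benzyloxy)-5-(triisopropylsilyloxy)phenoxy]-5-oxohex-2-enoate | O=C(OCc1ccccc1)/C=C(/OCc1ccccc1)CC(=O)COc1cc(OCc2ccccc2)cc(O[Si](C(C)C)(C(C)C)C(C)C)c1 | intermediate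
12 | 5-(benzyloxy)-2-[3-(benzyloxy)-5-(triisopropylsilyloxy)phenoxy]cyclohex-4-ene-1,3-dione (racemic; not isolated) | O=C1CC(OCc2ccccc2)=CC(=O)C1Oc1cc(OCc2ccccc2)cc(O[Si](C(C)C)(C(C)C)C(C)C)c1 | intermediate
13 | 5-(benzyloxy)-2-[3-(benzyloxy)-5-(triisopropylsilyloxy)phenoxy]benzene-1,3-diol | Oc1cc(OCc2ccccc2)cc(O)c1Oc1cc(OCc2ccccc2)cc(O[Si](C(C)C)(C(C)C)C(C)C)c1 | intermediate
14 | 5-(benzyloxy)-2-[3-(benzyloxy)-5-(triisopropylsilyloxy)phenoxy]-1,3-bis(triisopropylsilyloxy)benzene | CC(C)[Si](Oc1cc(OCc2ccccc2)cc(O[Si](C(C)C)(C(C)C)C(C)C)c1Oc1cc(OCc2ccccc2)cc(O[Si](C(C)C)(C(C)C)C(C)C)c1)(C(C)C)C(C)C | intermediate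
15 | 3-[4-hydroxy-2,6-bis(triisopropylsilyloxy)phenoxy]-5-(triisopropylsilyloxy)phenol | CC(C)[Si](Oc1cc(O)cc(O[Si](C(C)C)(C(C)C)C(C)C)c1Oc1cc(O)cc(O[Si](C(C)C)(C(C)C)C(C)C)c1)(C(C)C)C(C)C | intermediate
16 | 3-[4-(sulfooxy)-2,6-bis(triisopropylsilyloxy)phenoxy]-5-(triisopropylsilyloxy)phenyl hydrogen sulfate | CC(C)[Si](Oc1cc(OS(=O)(=O)O)cc(O[Si](C(C)C)(C(C)C)C(C)C)c1Oc1cc(OS(=O)(=O)O)cc(O[Si](C(C)C)(C(C)C)C(C)C)c1)(C(C)C)C(C)C | intermediate
17 | 3-[2,6-dihydroxy-4-(sulfooxy)phenoxy]-5-hydroxyphenyl hydrogen sulfate | O=S(=O)(O)Oc1cc(O)cc(Oc2c(O)cc(OS(=O)(=O)O)cc2O)c1 | target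

## Step count and least certain steps

Total: 10 steps. Longest linear sequence: 9 steps (steps 1, 2, 3, 5, 6, 7, 8, 9, 10 from 1); step 4 is a one-step side branch.

Step 6 (key step). The likeliest failure is closure through the ketone enol oxygen (lactonisation) that is not reversed fast enough. This is plausible because the base rests on the more acidic C5' methylene and the C1' enolate is only a minor partner in the equilibrium; slow ring closure would then let intermolecular condensation and desilylation take over. Fallback: give up building ring B and make the C1'–O bond by copper-catalysed coupling, starting from 2 and returning at 14.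
- 2 is protected with MOMCl and iPr2NEt in CH2Cl2 to give 5-(benzyloxy)-1,3-bis(methoxymethoxy)benzene F1.
- Directed ortho-lithiation between the two acetal oxygens (n-BuLi, THF, 0 °C), then I2, should give 5-(benzyloxy)-2-iodo-1,3-bis(methoxymethoxy)benzene F2.
- Ullmann-type coupling of F2 with an excess of 2 (CuI, picolinic acid, K3PO4, DMSO, 90 °C) should give 3-(benzyloxy)-5-[4-(benzyloxy)-2,6-bis(methoxymethoxy)phenoxy]phenol F3.
- HCl in MeOH removes both acetals to give 5-(benzyloxy)-2-[3-(benzyloxy)-5-hydroxyphenoxy]benzene-1,3-diol F4.
- TIPSOTf (3.5 equiv) and 2,6-lutidine silylate all three phenols and deliver 14.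

This uses the hindered coupling the main route avoids, and that coupling should be expected to be slow.

Step 5. Proton transfer from the α-aryloxy amide to the dienolate may compete with addition, the dienolate may react through its α-carbon, and the product may lactonise during work-up. Fallback, from 5 back to 11: iBu2AlH in THF at −78 °C reduces 5 to 2-[3-(benzyloxy)-5-(triisopropylsilyloxy)phenoxy]acetaldehyde F5. Aldol addition of dienolate 9 at −78 °C with a cold quench (γ-attack is the normal course with aldehydes) gives racemic benzyl (E)-3-(benzyloxy)-6-[3-(benzyloxy)-5-(triisopropylsilyloxy)phenoxy]-5-hydroxyhex-2-enoate F6. Dess–Martin periodinane in CH2Cl2 oxidises F6 to 11.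

Step 4. Etherification may stall at incomplete conversion, benzyl alcohol may self-condense under acid, and the geometry may not equilibrate fully. Fallback, from 7 back to 8: but-2-ynoic acid is esterified with 7 (DCC, DMAP, CH2Cl2) to benzyl but-2-ynoate F7. A second molecule of 7 is then added across the triple bond with catalytic NaOCH2Ph in THF; this conjugate addition equilibrates by addition–elimination to the (E) enol ether 8.

Step 9. Sulfation may stop at the mono-sulfate, silyl groups may be lost during prolonged exposure to pyridinium salts, and the amphiphilic salts may prove hard to separate. Fallback, from 15 back to 16: 2,2,2-trichloroethyl chlorosulfate, Et3N and DMAP in THF convert 15 into the neutral diester 3-{4-[(2,2,2-trichloroethoxy)sulfonyloxy]-2,6-bis(triisopropylsilyloxy)phenoxy}-5-(triisopropylsilyloxy)phenyl 2,2,2-trichloroethyl sulfate F8, which can be purified on silica. Zn and HCO2NH4 in MeOH then remove both trichloroethyl groups and give 16 as its ammonium salt.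

Step 1. Benzylation at ring carbon and over-benzylation may erode the yield, since the phloroglucinol anion is an ambident nucleophile. Fallback, from 1 back to 4: an excess of 1 is alkylated first with 3 (K2CO3, NaI, MeCN), which is a harder electrophile and should prefer oxygen, to give 2-(3,5-dihydroxyphenoxy)-N-methoxy-N-methylacetamide F9. One hydroxyl of F9 is then etherified with 7 under Mitsunobu conditions (PPh3, DIAD, THF, 1 equiv of 7) to give 4.

## Further compounds

F1 | step 6 | 5-(benzyloxy)-1,3-bis(methoxymethoxy)benzene | COCOc1cc(OCOC)cc(OCc2ccccc2)c1
F2 | step 6 | 5-(benzyloxy)-2-iodo-1,3-bis(methoxymethoxy)benzene | COCOc1cc(OCc2ccccc2)cc(OCOC)c1I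
F3 | step 6 | 3-(benzyloxy)-5-[4-(benzyloxy)-2,6-bis(methoxymethoxy)phenoxy]phenol | COCOc1cc(OCc2ccccc2)cc(OCOC)c1Oc1cc(O)cc(OCc2ccccc2)c1
F4 | step 6 | 5-(benzyloxy)-2-[3-(benzyloxy)-5-hydroxyphenoxy]benzene-1,3-diol | Oc1cc(OCc2ccccc2)cc(Oc2c(O)cc(OCc3ccccc3)cc2O)c1
F5 | step 5 | 2-[3-(benzyloxy)-5-(triisopropylsilyloxy)phenoxy]acetaldehyde | O=CCOc1cc(OCc2ccccc2)cc(O[Si](C(C)C)(C(C)C)C(C)C)c1
F6 | step 5 | benzyl (E)-3-(benzyloxy)-6-[3-(benzyloxy)-5-(triisopropylsilyloxy)phenoxy]-5-hydroxyhex-2-enoate (racemic) | O=C(OCc1ccccc1)/C=C(/OCc1ccccc1)CC(O)COc1cc(OCc2ccccc2)cc(O[Si](C(C)C)(C(C)C)C(C)C)c1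
F7 | step 4 | benzyl but-2-ynoate | CC#CC(=O)OCc1ccccc1
F8 | step 9 | 3-{4-[(2,2,2-trichloroethoxy)sulfonyloxy]-2,6-bis(triisopropylsilyloxy)phenoxy}-5-(triisopropylsilyloxy)phenyl 2,2,2-trichloroethyl sulfate | CC(C)[Si](Oc1cc(OS(=O)(=O)OCC(Cl)(Cl)Cl)cc(O[Si](C(C)C)(C(C)C)C(C)C)c1Oc1cc(OS(=O)(=O)OCC(Cl)(Cl)Cl)cc(O[Si](C(C)C)(C(C)C)C(C)C)c1)(C(C)C)C(C)C
F9 | step 1 | 2-(3,5-dihydroxyphenoxy)-N-methoxy-N-methylacetamide | CON(C)C(=O)COc1cc(O)cc(O)c1
A1 | alternative 1 | 3-[2,6-bis(tert-butyldimethylsilyloxy)-4-hydroxyphenoxy]-5-(tert-butyldimethylsilyloxy)phenol | CC(C)(C)[Si](C)(C)Oc1cc(O)cc(Oc2c(O[Si](C)(C)C(C)(C)C)cc(O)cc2O[Si](C)(C)C(C)(C)C)c1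
A2 | alternative 1 | tert-butyl{3-[2,6-bis(tert-butyldimethylsilyloxy)phenoxy]phenoxy}dimethylsilane | CC(C)(C)[Si](C)(C)Oc1cccc(Oc2c(O[Si](C)(C)C(C)(C)C)cccc2O[Si](C)(C)C(C)(C)C)c1
A3 | alternative 2 | 3-[2,6-bis(benzyloxy)-4-(triisopropylsilyloxy)phenoxy]-5-(triisopropylsilyloxy)phenol | Oc1cc(O[Si](C(C)C)(C(C)C)C(C)C)cc(Oc2c(OCc3ccccc3)cc(O[Si](C(C)C)(C(C)C)C(C)C)cc2OCc2ccccc2)c1
A4 | alternative 2 | 3-[2,6-bis(benzyloxy)-4-(triisopropylsilyloxy)phenoxy]cyclobut-2-en-1-one | O=C1C=C(Oc2c(OCc3ccccc3)cc(O[Si](C(C)C)(C(C)C)C(C)C)cc2OCc2ccccc2)C1
A5 | alternative 2 | ethynyloxy(triisopropyl)silane | C#CO[Si](C(C)C)(C(C)C)C(C)C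
A6 | alternative 3 | dibenzyl 2-(benzyloxy)-5-[3-(benzyloxy)-5-(triisopropylsilyloxy)phenoxy]-4,6-dihydroxybenzene-1,3-dicarboxylate | O=C(OCc1ccccc1)c1c(O)c(Oc2cc(OCc3ccccc3)cc(O[Si](C(C)C)(C(C)C)C(C)C)c2)c(O)c(C(=O)OCc2ccccc2)c1OCc1ccccc1
A7 | alternative 3 | dibenzyl 2-[3-(benzyloxy)-5-(triisopropylsilyloxy)phenoxy]propanedioate | O=C(OCc1ccccc1)C(Oc1cc(OCc2ccccc2)cc(O[Si](C(C)C)(C(C)C)C(C)C)c1)C(=O)OCc1ccccc1
A8 | alternative 3 | dibenzyl (E)-3-(benzyloxy)pent-2-enedioate | O=C(OCc1ccccc1)/C=C(/OCc1ccccc1)CC(=O)OCc1ccccc1
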